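All runs are simulated from invented constants; noise was put on by code.

If every proton set free when electrophile meets nucleophile lands on the nucleophile and not on the buffer base, each target costs two nucleophiles, and that is how I read the two earlier runs, which burst and then stall.

all flasks: electrophile 0.088 M; nucleophile 0.0792 M; buffer base 0.264 M; protic impurity 0.0176 M

| run | buffer acid | remark | time |
|---|---|---|---|
| teal | 12 mM | run made earlier |  |
| violet | 19 mM | run made earlier |  |
| flask | 8.80 mM |  | 50 min |

| run | time / min | electrophile / % | target / % |
|---|---|---|---|
| teal | 2.00 | 67.2 | 30.7 |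
| teal | 6.00 | 60.5 | 40.4 |
| teal | 12.0 | 54.9 | 37.5 |
| teal | 15.0 | 55.0 | 41.4 |
| teal | 25.0 | 51.6 | 39.5 |
| teal | 30.0 | 49.7 | 40.9 |
| teal | 40.0 | 48.8 | 43.1 |
| violet | 2.00 | 71.3 | 28.4 |
| violet | 6.00 | 60.5 | 33.6 |
| violet | 12.0 | 59.2 | 34.8 |
| violet | 15.0 | 57.2 | 36.6 |
| violet | 25.0 | 54.5 | 37.4 |
| violet | 30.0 | 53.4 | 37.3 |
| violet | 40.0 | 49.9 | 37.1 |

(readings scatter by 1 percentage point)

- the numbers in the tables scatter by 1 percentage point (one standard deviation)
- the earlier runs do not show the pH; that part of a forecast is a guess

- part of the electrophile that has reacted at 50 min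
- pH of the solution at 50 min

I solved two extreme versions of the flask. With the buffer base catching every proton, the reaction ran to the nucleophile's charge, 90.0% of the electrophile. With the nucleophile catching every proton, the charged buffer acid first took its share of the nucleophile, and the reaction stopped at what I called the burst ceiling: half of the remaining nucleophile, as a part of the electrophile charged, 40.0% for this flask. The same reckoning gave 38.2% for teal and 34.2% for violet. At 12.0 min teal and violet read 37.5% and 34.8% of target, well below the first extreme, so I placed the flask's target close to the second. At 40.0 min the reacted part read in teal stood 13 percentage points above its ceiling, and its late slope, read from the same scattered table and carried on, gave an estimated 2.2 points more by 50 min. Laid on this flask's ceiling, that made my own estimate 55.2% reacted.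

The forecast gave 55% (51% to 59%) and pH 7.8 (6.3 to 9.5), the pH being “purely a guess”.

The flask gave 55.6% reacted and pH 6.48.

    electrophile + nucleophile → acid + target + leaving group (k = 6.26 M⁻¹ min⁻¹)
    protonated nucleophile ⇌ nucleophile + acid, settled at all times (K = 2.00 × 10⁻⁹ M)
    buffer acid ⇌ buffer base + acid, settled at all times (K = 7.90 × 10⁻⁶ M)
    electrophile + protic impurity → quenched substrate (k = 0.280 M⁻¹ min⁻¹)
    target ⇌ isomer of the product (K = 2.49, k = 0.00112 min⁻¹)
    target → over-reaction product (k = 3.79 × 10⁻⁴ min⁻¹)

At 5.00 min this flask held 39.2% of target against its ceiling of 40.0%. At 50.0 min this flask's nucleophile, the limiting reagent, was 0.290% of its charge free, 0.0384 M stood as protonated nucleophile, and the buffer acid had grown to 126% of its charge. The neighbouring flask, charged with 0.053 M of electrophile, has a ceiling of 66.4%; at 50.0 min it had 77.8% of its electrophile reacted and held 66.4% of target.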